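Rings A and B are unravelled together to an acyclic (S)-configured β-keto ester in which C10 and C1 form an isopropenyl group on C5. One manganese triacetate/copper diacetate radical cascade closes ring A through the C1–C2 bond and ring B through C9–C10, sets C10 and C9 from C5, and leaves the C8=C17 alkene for later hydroboration. It exploits the C3 oxygen next to C2, the methyl-bearing quaternary C10 and the isoprenoid C8=C9 unit of ring B. The branched precursor comes from methyl (2Z,6E)-farnesoate: an enantioselective Ireland–Claisen rearrangement of its 12-isobutyrate delivers C3/C4 with both methyls to C5.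

Key step: step 8

Remark: atom numbers follow labdane numbering (C17 = formyl carbon, C20 = methyl on C10). The enantiomer of the boron controller of step 6 is chosen to induce (S)-C5.

Step 1
Reactants: 1 geranyl bromide, 2 methyl acetoacetate
Product: 4 methyl (6E)-7,11-dimethyl-3-oxododeca-6,10-dienoate, via acetoacetate dianion 3 (not isolated)
Conditions: 2, NaH, THF, 0 °C; n-BuLi, 0 °C; then 1, 0 °C → rt; aq. HCl
Reagents that add atoms: none
Why: γ-Alkylation of the acetoacetate dianion: the more basic terminal carbanion displaces the primary allylic bromide by SN2, so the (E)-alkene of 1 is kept and no stereocentre is formed.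

Step 2
Reactants: 4 methyl (6E)-7,11-dimethyl-3-oxododeca-6,10-dienoate
Product: 5 methyl (2E,6E)-7,11-dimethyl-3-{[(trifluoromethyl)sulfonyl]oxy}dodeca-2,6,10-trienoate
Conditions: Tf2O, 25% aq. Me4NOH, hexanes, 5 °C
Reagents that add atoms: trifluoromethanesulfonic anhydride, O=S(=O)(OS(=O)(=O)C(F)(F)F)C(F)(F)F
Why: O-Sulfonylation of the β-keto ester enolate; with the non-chelating tetramethylammonium counter-ion the open enolate should give the (2E)-enol triflate, with the triflate trans to the ester.

Step 3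
Reactants: 5 methyl (2E,6E)-7,11-dimethyl-3-{[(trifluoromethyl)sulfonyl]oxy}dodeca-2,6,10-trienoate
Product: 6 methyl (2Z,6E)-3,7,11-trimethyldodeca-2,6,10-trienoate
Conditions: MeMgBr, Fe(acac)3 (5 mol%), THF–NMP, −30 °C
Reagents that add atoms: methylmagnesium bromide, C[Mg]Br
Why: Iron-catalysed Kumada-type coupling of the enol triflate replaces the triflate by methyl with retention, so the chain stays cis to the ester and the (2Z)-enoate of the target is fixed here.

Step 4
Reactants: 6 methyl (2Z,6E)-3,7,11-trimethyldodeca-2,6,10-trienoate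
Product: 7 methyl (2Z,6E,10E)-12-hydroxy-3,7,11-trimethyldodeca-2,6,10-trienoate
Conditions: SeO2 (0.1 equiv), t-BuOOH (70% aq.), salicylic acid (0.1 equiv), CH2Cl2, 0 °C → rt
Reagents that add atoms: tert-butyl hydroperoxide, CC(C)(C)OO
Why: Selenium dioxide allylic oxidation (ene reaction, then [2,3]-sigmatropic shift) should attack the most electron-rich terminal trisubstituted alkene at its (E)-methyl group, the conjugated alkene being deactivated; the (10E) geometry follows from the mechanism.

Step 5
Reactants: 7 methyl (2Z,6E,10E)-12-hydroxy-3,7,11-trimethyldodeca-2,6,10-trienoate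
Product: 8 methyl (2Z,6E,10E)-3,7,11-trimethyl-12-[(2-methylpropanoyl)oxy]dodeca-2,6,10-trienoate
Conditions: (i-PrCO)2O, DMAP (cat.), pyridine, 0 °C → rt
Reagents that add atoms: 2-methylpropanoic anhydride, CC(C)C(=O)OC(=O)C(C)C
Why: Nucleophile-catalysed acylation of the primary allylic alcohol installs the future C3, C4 and both C4 methyls; no stereochemical change.

Step 6
Reactants: 8 methyl (2Z,6E,10E)-3,7,11-trimethyl-12-[(2-methylpropanoyl)oxy]dodeca-2,6,10-trienoate
Product: 10 (3S,6E,10Z)-12-methoxy-2,2,6,10-tetramethyl-12-oxo-3-(prop-1-en-2-yl)dodeca-6,10-dienoic acid, via boron ketene acetal 9 (not isolated)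
Conditions: the enantiomer of C2-symmetric [ArSO2NHCH(Ph)]2 (Ar = 3,5-(CF3)2C6H3) that gives (S)-10, BBr3, CH2Cl2, rt, then evaporation; 8, Et3N, toluene–hexane, −78 °C → 4 °C; aq. work-up
Reagents that add atoms: none
Why: Ireland–Claisen rearrangement in its chiral boron ketene acetal version: soft enolisation gives 9, whose chair [3,3] transition state forms the C4–C5 bond and turns C10/C1 into the isopropenyl group, and the C2-symmetric bis-sulfonamide on boron should shield one face of the (E)-allyl terminus to give (S)-C5.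

Step 7
Reactants: 10 (3S,6E,10Z)-12-methoxy-2,2,6,10-tetramethyl-12-oxo-3-(prop-1-en-2-yl)dodeca-6,10-dienoic acid
Product: 12 dimethyl (5S,8E,12Z)-4,4,8,12-tetramethyl-3-oxo-5-(prop-1-en-2-yl)tetradeca-8,12-dienedioate, via acyl imidazolide 11 (not isolated)
Conditions: CDI, THF, rt; then Mg(O2CCH2CO2Me)2, 45 °C; 1 M HCl
Reagents that add atoms: magnesium bis(3-methoxy-3-oxopropanoate), COC(=O)CC(=O)[O-].COC(=O)CC(=O)[O-].[Mg+2]
Why: Malonate half-ester homologation (C-acylation of the magnesium malonate by the acyl imidazolide, then decarboxylation) adds C2 and its ester without a base strong enough to touch C5 or the enoate.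

Step 8
Reactants: 12 dimethyl (5S,8E,12Z)-4,4,8,12-tetramethyl-3-oxo-5-(prop-1-en-2-yl)tetradeca-8,12-dienedioate
Product: 13 methyl (2Z)-5-[(1R,4aS,8aS)-7-(methoxycarbonyl)-5,5,8a-trimethyl-2-methylidene-6-oxodecahydronaphthalen-1-yl]-3-methylpent-2-enoate
Conditions: Mn(OAc)3·2H2O (2.2 equiv), Cu(OAc)2·H2O (1.0 equiv), degassed AcOH, 25 °C
Reagents that add atoms: none
Why: Manganese triacetate oxidises the enol of the β-keto ester to the C2 radical, which attacks C1 of the 1,1-disubstituted C1=C10 alkene; the tertiary C10 radical then attacks C9 of the (E)-C8=C9 alkene, and copper diacetate oxidises the tertiary C8 radical to an organocopper species that eliminates towards C17. The closest known reaction type is the manganese triacetate/copper diacetate oxidative free-radical polycyclisation of unsaturated β-keto esters; after the first closure the intermediate is the same ring A radical at C10 as in the usual chain connectivity. Ring A closes 6-endo-trig through the C1–C2 bond and ring B closes 6-endo-trig through the C9–C10 bond. C10 is set by the chair–chair transition state in which the chain on the existing (S)-C5 centre is equatorial, which gives the trans ring fusion, and C9 is set by the (E) geometry of C8=C9, which places the side chain equatorial and cis to the C10 methyl; C2 is epimerisable and is removed in step 9. The step needs 6-endo over 5-exo closure (secured by attack at the unsubstituted C1 and by the ketone inside the forming ring), elimination to the exocyclic rather than the endocyclic alkene (the organocopper intermediate prefers the less substituted alkene), no addition of the C8 radical to the conjugated ester (its β-carbon is fully substituted and a full equivalent of copper diacetate traps the radical) and no further oxidation of the enolisable product (limited by the 2.2 equiv of oxidant).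

Step 9
Reactants: 13 methyl (2Z)-5-[(1R,4aS,8aS)-7-(methoxycarbonyl)-5,5,8a-trimethyl-2-methylidene-6-oxodecahydronaphthalen-1-yl]-3-methylpent-2-enoate
Product: 14 methyl (2Z)-3-methyl-5-[(1R,4aS,8aS)-5,5,8a-trimethyl-2-methylidene-6-oxodecahydronaphthalen-1-yl]pent-2-enoate
Conditions: LiCl, H2O, DMSO, 140 °C
Reagents that add atoms: none
Why: Krapcho dealkoxycarbonylation: chloride demethylates only the activated β-keto ester and the carboxylate loses CO2, so the C2 centre disappears while the conjugated ester and the other stereocentres are untouched.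

Step 10
Reactants: 14 methyl (2Z)-3-methyl-5-[(1R,4aS,8aS)-5,5,8a-trimethyl-2-methylidene-6-oxodecahydronaphthalen-1-yl]pent-2-enoate
Product: 15 methyl (2Z)-5-[(1R,4aS,6R,8aS)-6-hydroxy-5,5,8a-trimethyl-2-methylidenedecahydronaphthalen-1-yl]-3-methylpent-2-enoate
Conditions: NaBH4, MeOH, 0 °C
Reagents that add atoms: none
Why: Borohydride reduction of the 4,4-dimethyl-3-ketone of a trans-decalin: hydride should add axially, from the face opposite the C10 methyl and the axial C4 methyl, to give the equatorial (R)-alcohol at C3; the β,β-disubstituted enoate is not reduced.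

Step 11
Reactants: 15 methyl (2Z)-5-[(1R,4aS,6R,8aS)-6-hydroxy-5,5,8a-trimethyl-2-methylidenedecahydronaphthalen-1-yl]-3-methylpent-2-enoate
Product: 17 methyl (2Z)-5-[(1R,2R,4aS,6R,8aS)-6-hydroxy-2-(hydroxymethyl)-5,5,8a-trimethyldecahydronaphthalen-1-yl]-3-methylpent-2-enoate, via bis-9-BBN adduct 16 (not isolated)
Conditions: 9-BBN (3 equiv), THF, 50 °C; then 30% H2O2, aq. NaOAc, 0 °C → rt
Reagents that add atoms: hydrogen peroxide, OO
Why: Hydroboration–oxidation: 9-BBN should add anti-Markovnikov to the exocyclic alkene from the face opposite the axial C10 methyl, delivering H to C8 on that face so that C17 becomes axial and syn to the C10 methyl (8R); the conjugated ester is inert to 9-BBN and the buffered oxidation spares it.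

Step 12
Reactants: 17 methyl (2Z)-5-[(1R,2R,4aS,6R,8aS)-6-hydroxy-2-(hydroxymethyl)-5,5,8a-trimethyldecahydronaphthalen-1-yl]-3-methylpent-2-enoate
Product: 18 methyl (2Z)-5-[(1R,2R,4aS,6R,8aS)-2-formyl-6-hydroxy-5,5,8a-trimethyldecahydronaphthalen-1-yl]-3-methylpent-2-enoate
Conditions: TEMPO (10 mol%), PhI(OAc)2, CH2Cl2, rt
Reagents that add atoms: none
Why: Oxoammonium (TEMPO) oxidation with PhI(OAc)2 as terminal oxidant is selective for the primary over the hindered secondary alcohol and runs without base, so the axial formyl group at C8 should not epimerise.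

Compound list
1 | (2E)-1-bromo-3,7-dimethylocta-2,6-diene (geranyl bromide) | BrC/C=C(\C)CCC=C(C)C | starting material
2 | methyl 3-oxobutanoate (methyl acetoacetate) | COC(=O)CC(C)=O | starting material
3 | sodium lithium dianion of methyl acetoacetate | [Na+].[Li+].COC(=O)[CH-]C(=O)[CH2-] | intermediate
4 | methyl (6E)-7,11-dimethyl-3-oxododeca-6,10-dienoate | COC(=O)CC(=O)CC/C=C(\C)CCC=C(C)C | intermediate
5 | methyl (2E,6E)-7,11-dimethyl-3-{[(trifluoromethyl)sulfonyl]oxy}dodeca-2,6,10-trienoate | COC(=O)/C=C(/OS(=O)(=O)C(F)(F)F)CC/C=C(\C)CCC=C(C)C | intermediate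
6 | methyl (2Z,6E)-3,7,11-trimethyldodeca-2,6,10-trienoate (methyl (2Z,6E)-farnesoate) | COC(=O)/C=C(/C)CC/C=C(\C)CCC=C(C)C | intermediate
7 | methyl (2Z,6E,10E)-12-hydroxy-3,7,11-trimethyldodeca-2,6,10-trienoate | COC(=O)/C=C(/C)CC/C=C(\C)CC/C=C(\C)CO | intermediate
8 | methyl (2Z,6E,10E)-3,7,11-trimethyl-12-[(2-methylpropanoyl)oxy]dodeca-2,6,10-trienoate | COC(=O)/C=C(/C)CC/C=C(\C)CC/C=C(\C)COC(=O)C(C)C | intermediate
9 | boron ketene acetal of 8 carrying the trans-4,5-diphenyl-1,3-bis{[3,5-bis(trifluoromethyl)phenyl]sulfonyl}-1,3,2-diazaborolidin-2-yl group on the enol oxygen (hand of the controller not drawn) | COC(=O)/C=C(/C)CC/C=C(\C)CC/C=C(\C)COC(=C(C)C)OB1N(S(=O)(=O)c2cc(cc(c2)C(F)(F)F)C(F)(F)F)C(c2ccccc2)C(c2ccccc2)N1S(=O)(=O)c1cc(cc(c1)C(F)(F)F)C(F)(F)F | intermediate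
10 | (3S,6E,10Z)-12-methoxy-2,2,6,10-tetramethyl-12-oxo-3-(prop-1-en-2-yl)dodeca-6,10-dienoic acid | COC(=O)/C=C(/C)CC/C=C(\C)CC[C@@H](C(C)=C)C(C)(C)C(O)=O | intermediate
11 | acyl imidazolide of 10: methyl (2Z,6E,10S)-12-(1H-imidazol-1-yl)-3,7,11,11-tetramethyl-12-oxo-10-(prop-1-en-2-yl)dodeca-2,6-dienoate | COC(=O)/C=C(/C)CC/C=C(\C)CC[C@@H](C(C)=C)C(C)(C)C(=O)n1ccnc1 | intermediate
12 | dimethyl (5S,8E,12Z)-4,4,8,12-tetramethyl-3-oxo-5-(prop-1-en-2-yl)tetradeca-8,12-dienedioate | COC(=O)/C=C(/C)CC/C=C(\C)CC[C@@H](C(C)=C)C(C)(C)C(=O)CC(=O)OC | intermediate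
13 | methyl (2Z)-5-[(1R,4aS,8aS)-7-(methoxycarbonyl)-5,5,8a-trimethyl-2-methylidene-6-oxodecahydronaphthalen-1-yl]-3-methylpent-2-enoate (ring position 7 = C2, epimer/enol mixture) | COC(=O)/C=C(/C)CC[C@@H]1C(=C)CC[C@@H]2C(C)(C)C(=O)C(C(=O)OC)C[C@@]12C | intermediate
14 | methyl (2Z)-3-methyl-5-[(1R,4aS,8aS)-5,5,8a-trimethyl-2-methylidene-6-oxodecahydronaphthalen-1-yl]pent-2-enoate | COC(=O)/C=C(/C)CC[C@@H]1C(=C)CC[C@@H]2C(C)(C)C(=O)CC[C@@]12C | intermediate
15 | methyl (2Z)-5-[(1R,4aS,6R,8aS)-6-hydroxy-5,5,8a-trimethyl-2-methylidenedecahydronaphthalen-1-yl]-3-methylpent-2-enoate | COC(=O)/C=C(/C)CC[C@@H]1C(=C)CC[C@@H]2C(C)(C)[C@H](O)CC[C@@]12C | intermediate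
16 | bis-9-BBN adduct of 15 (9-borabicyclo[3.3.1]nonan-9-yl on C17 and on the C3 oxygen) | COC(=O)/C=C(/C)CC[C@@H]1[C@H](CB3C4CCCC3CCC4)CC[C@@H]2C(C)(C)[C@H](OB3C4CCCC3CCC4)CC[C@@]12C | intermediate
17 | methyl (2Z)-5-[(1R,2R,4aS,6R,8aS)-6-hydroxy-2-(hydroxymethyl)-5,5,8a-trimethyldecahydronaphthalen-1-yl]-3-methylpent-2-enoate | COC(=O)/C=C(/C)CC[C@@H]1[C@H](CO)CC[C@@H]2C(C)(C)[C@H](O)CC[C@@]12C | intermediate
18 | methyl (2Z)-5-[(1R,2R,4aS,6R,8aS)-2-formyl-6-hydroxy-5,5,8a-trimethyldecahydronaphthalen-1-yl]-3-methylpent-2-enoate | COC(=O)/C=C(/C)CC[C@@H]1[C@H](C=O)CC[C@@H]2C(C)(C)[C@H](O)CC[C@@]12C | target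

Total step count: 12. Longest linear sequence: 12 steps (from 1 and 2).

Steps most likely to fail

Step 8. The C8 radical may add to the conjugated ester instead of being oxidised, the C10 radical may be oxidised before the second closure, the enolisable product may be oxidised further, or elimination may give endocyclic alkenes. The fallback is a cationic closure that sets out from acid 10. Oxalyl chloride should give the acid chloride, methyl (2Z,6E,10S)-12-chloro-3,7,11,11-tetramethyl-12-oxo-10-(prop-1-en-2-yl)dodeca-2,6-dienoate F1, and diazomethane should convert it into the diazoketone, methyl (2Z,6E,10S)-13-diazo-3,7,11,11-tetramethyl-12-oxo-10-(prop-1-en-2-yl)trideca-2,6-dienoate F2. BF3·OEt2 in CH2Cl2 at −20 °C should then trigger the acid-promoted diazoketone–polyene cyclisation (C2 diazonium attacked by C1, C10 cation attacked by C9, proton loss from C17). This route has no oxidant and the conjugated ester is inert to cations. It comes back to the route at ketone 14, after removal of any endocyclic alkene isomers on AgNO3-impregnated silica.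

Step 6. Enolisation of the α-branched ester may be sluggish, the conjugated ester may enolise vinylogously, or the controller may discriminate the allyl faces poorly. The fallback sets out from alcohol 7. Acylation with 2-bromo-2-methylpropanoyl bromide in pyridine should give methyl (2Z,6E,10E)-12-[(2-bromo-2-methylpropanoyl)oxy]-3,7,11-trimethyldodeca-2,6,10-trienoate F3. Zinc dust and Me3SiCl in refluxing THF should bring about the base-free Reformatsky–Claisen rearrangement to the racemic acid, (6E,10Z)-12-methoxy-2,2,6,10-tetramethyl-12-oxo-3-(prop-1-en-2-yl)dodeca-6,10-dienoic acid F4. Classical resolution through the crystalline 1-phenylethylammonium salt of the (3S)-acid F5 (using the enantiomer of the amine that crystallises with this acid) and acidification comes back to the route at acid 10.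

Step 4. Oxidation may spread to the internal allylic positions or run on to the enal, with loss of material. The fallback sets out from ester 6. NBS in aqueous THF should give the terminal bromohydrin, methyl (2Z,6E)-10-bromo-11-hydroxy-3,7,11-trimethyldodeca-2,6-dienoate F6, and K2CO3 in MeOH the epoxide, methyl (2Z,6E)-9-(3,3-dimethyloxiran-2-yl)-3,7-dimethylnona-2,6-dienoate F7. H5IO6 in ether should cleave it to the aldehyde, methyl (2Z,6E)-3,7-dimethyl-10-oxodeca-2,6-dienoate F8. Wittig reaction with 2-(triphenylphosphoranylidene)propanal should give the (E)-enal, methyl (2Z,6E,10E)-3,7,11-trimethyl-12-oxododeca-2,6,10-trienoate F9, and Luche reduction (NaBH4, CeCl3·7H2O, MeOH) comes back to the route at alcohol 7.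

Further compounds
F1 | step 8 | methyl (2Z,6E,10S)-12-chloro-3,7,11,11-tetramethyl-12-oxo-10-(prop-1-en-2-yl)dodeca-2,6-dienoate | COC(=O)/C=C(/C)CC/C=C(\C)CC[C@@H](C(C)=C)C(C)(C)C(Cl)=O
F2 | step 8 | methyl (2Z,6E,10S)-13-diazo-3,7,11,11-tetramethyl-12-oxo-10-(prop-1-en-2-yl)trideca-2,6-dienoate | COC(=O)/C=C(/C)CC/C=C(\C)CC[C@@H](C(C)=C)C(C)(C)C(=O)C=[N+]=[N-]
F3 | step 6 | methyl (2Z,6E,10E)-12-[(2-bromo-2-methylpropanoyl)oxy]-3,7,11-trimethyldodeca-2,6,10-trienoate | COC(=O)/C=C(/C)CC/C=C(\C)CC/C=C(\C)COC(=O)C(C)(C)Br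
F4 | step 6 | racemic (6E,10Z)-12-methoxy-2,2,6,10-tetramethyl-12-oxo-3-(prop-1-en-2-yl)dodeca-6,10-dienoic acid | COC(=O)/C=C(/C)CC/C=C(\C)CCC(C(C)=C)C(C)(C)C(O)=O
F5 | step 6 | 1-phenylethylammonium (3S,6E,10Z)-12-methoxy-2,2,6,10-tetramethyl-12-oxo-3-(prop-1-en-2-yl)dodeca-6,10-dienoate (hand of the amine not drawn) | COC(=O)/C=C(/C)CC/C=C(\C)CC[C@@H](C(C)=C)C(C)(C)C([O-])=O.CC([NH3+])c1ccccc1
F6 | step 4 | methyl (2Z,6E)-10-bromo-11-hydroxy-3,7,11-trimethyldodeca-2,6-dienoate (racemic) | COC(=O)/C=C(/C)CC/C=C(\C)CCC(Br)C(C)(C)O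
F7 | step 4 | methyl (2Z,6E)-9-(3,3-dimethyloxiran-2-yl)-3,7-dimethylnona-2,6-dienoate (racemic) | COC(=O)/C=C(/C)CC/C=C(\C)CCC1OC1(C)C
F8 | step 4 | methyl (2Z,6E)-3,7-dimethyl-10-oxodeca-2,6-dienoate | COC(=O)/C=C(/C)CC/C=C(\C)CCC=O
F9 | step 4 | methyl (2Z,6E,10E)-3,7,11-trimethyl-12-oxododeca-2,6,10-trienoate | COC(=O)/C=C(/C)CC/C=C(\C)CC/C=C(\C)C=O
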